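**Plan**

- Carotenoid numbering is used, with the hydroxy-ring half primed. The C14=C15–C15'=C14' diene around the C15–C15' single bond of the retro chain is read as a reduced 2-yne-1,4-diol. This cuts C14–C15 and C15'–C14' and leaves acetylene (C15, C15') plus two C19 aldehydes whose α-carbons C13 and C13' are sp2.
- The cyclohexa-2,4-diene ring of the unprimed half is traced to the 3'-hydroxy ring by loss of water (C2=C3), so both aldehydes come from one silyl-protected hydroxy C19 aldehyde.
- That aldehyde is cut at C12'=C13' and C10'=C11' (two Wittig reactions) and at C6'=C7'/C8'=C9' (a second ynediol reductive elimination), giving a C5 alkynol and the ring enone.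
- Forward: the only ring comes from ketoisophorone and no ring is closed later. The chain grows C7'–C10', then C11'–C12', then C13'–C14'. The material is split and one part dehydrated; the halves are joined through ethynylmagnesium bromide, followed by reductive elimination, iodine equilibration and desilylation.
- Stereochemistry: the single stereocentre C3' comes from an enzymatic ene-reduction (ring methyl centre) relayed to the carbinol by substrate-controlled hydride reduction. Double-bond geometry comes from stabilised ylides, the reductive eliminations and a final iodine equilibration.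

Key step: step 12

Remark on the chemistry: both exocyclic ring–chain double bonds of the target place the chain syn to the gem-dimethyl carbon (C8 syn to C1, C8' syn to C1'; CIP gives Z on the diene ring and E on the hydroxy ring). This is assumed to be the thermodynamically preferred arrangement, so equilibrating steps should converge on it.

**Route**

Step 1
Reactants: 1 ketoisophorone (2,6,6-trimethylcyclohex-2-ene-1,4-dione)
Product: 2 (6R)-levodione [(6R)-2,2,6-trimethylcyclohexane-1,4-dione]
Conditions: ene-reductase (old yellow enzyme), NADP+ (cat.), glucose dehydrogenase, D-glucose, phosphate buffer pH 6.5, 30 °C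
Reagents that add atoms: none
Why: Enzymatic asymmetric conjugate reduction (old-yellow-enzyme ene-reductase, cofactor recycled by glucose dehydrogenase): flavin hydride and an active-site proton add trans across the doubly activated C2=C3 bond, and the fixed binding mode of the enedione should set the methyl-bearing carbon as (R).

Step 2
Reactants: 2 (6R)-levodione
Product: 3 (4R,6R)-actinol [(4R,6R)-4-hydroxy-2,2,6-trimethylcyclohexan-1-one]
Conditions: LiBH(s-Bu)3 (1.05 equiv), THF, −78 °C; H2O
Reagents that add atoms: none
Why: Substrate-controlled hydride reduction with a bulky borohydride: the C1 carbonyl is shielded by the gem-dimethyl and methyl groups, and the axial C2 methyl blocks axial approach to C4, so equatorial delivery should give the axial (4R) alcohol trans to the C6 methyl.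

Step 3
Reactants: 3 (4R,6R)-actinol
Product: 4 (4R,6R)-4-(tert-butyldimethylsilyloxy)-2,2,6-trimethylcyclohexan-1-one
Conditions: TBSCl, imidazole, DMF, rt
Reagents that add atoms: tert-butyldimethylsilyl chloride, CC(C)(C)[Si](C)(C)Cl
Why: Standard imidazole-mediated silylation of a secondary alcohol; the silyl ether withstands organolithium, hydride and ylide reagents and leaves with fluoride without acid.

Step 4
Reactants: 4 (4R,6R)-4-(tert-butyldimethylsilyloxy)-2,2,6-trimethylcyclohexan-1-one
Product: 6 (S)-4-(tert-butyldimethylsilyloxy)-2,6,6-trimethylcyclohex-2-en-1-one, via trimethylsilyl enol ether 5 (not isolated)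
Conditions: LiN(i-Pr)2, Me3SiCl, THF, −78 → 0 °C; then Pd(OAc)2 (1 equiv), MeCN, rt
Reagents that add atoms: none
Why: Saegusa–Ito oxidation: C6 carries the only enolisable hydrogen, so the silyl enol ether forms regiospecifically, and β-hydride elimination from the oxa-π-allyl complex of divalent palladium gives the ring enone; the C6 centre is erased, the carbinol centre is untouched and is now called (S) only because the CIP priorities of its neighbours change.

Step 5
Reactants: 7 pyruvaldehyde dimethyl acetal (1,1-dimethoxypropan-2-one); 8 ethynylmagnesium bromide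
Product: 9 rac-1,1-dimethoxy-2-methylbut-3-yn-2-ol
Conditions: THF, 0 °C → rt; H2O
Reagents that add atoms: none
Why: Grignard 1,2-addition of an acetylide to a methyl ketone; the tertiary carbinol centre is racemic and is erased in step 7.

Step 6
Reactants: 6 (S)-4-(tert-butyldimethylsilyloxy)-2,6,6-trimethylcyclohex-2-en-1-one; 9 rac-1,1-dimethoxy-2-methylbut-3-yn-2-ol
Product: 10 (4S)-4-(tert-butyldimethylsilyloxy)-1-(3-hydroxy-4,4-dimethoxy-3-methylbut-1-yn-1-yl)-2,6,6-trimethylcyclohex-2-en-1-ol (mixture at both carbinol carbons)
Conditions: 9 (1.3 equiv), n-BuLi (2.6 equiv), THF, −78 → 0 °C; then 6, −78 °C → rt; H2O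
Reagents that add atoms: none
Why: 1,2-Addition of a lithium acetylide (the O,C-dilithio form of 9) to a hindered cyclohexenone, as practised in abscisic acid syntheses: the slim sp nucleophile reaches the flanked carbonyl and does not add in a conjugate sense; both new carbinol centres form without control and are removed in step 7.

Step 7
Reactants: 10 ring ynediol
Product: 12 retro-C14 aldehyde (2E)-4-[(1E,4S)-4-(tert-butyldimethylsilyloxy)-2,6,6-trimethylcyclohex-2-en-1-ylidene]-2-methylbut-2-enal, via retro-C14 dimethyl acetal 11 (not isolated)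
Conditions: LiAlH4, THF, 0 → 60 °C; H2O/aq. NaOH work-up; crude 11, PPTS (cat.), acetone–H2O, 0 °C → rt
Reagents that add atoms: water, O
Why: Whiting reductive 1,4-elimination of a 2-yne-1,4-diol: alkoxide-directed trans-hydroalumination of the triple bond, loss of one aluminate oxygen to an allenyl carbinol and SN2' hydride delivery with loss of the second oxygen give the C6=C7–C8=C9 diene, in which allylic strain with the C5 methyl should place C8 syn to C1; the vinylogous acetal then hydrolyses under buffered acid far faster than the allylic silyl ether ionises.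

Step 8
Reactants: 12 retro-C14 aldehyde; 13 (1,3-dioxolan-2-ylmethyl)triphenylphosphonium bromide
Product: 15 retro-C16 aldehyde (2E,4E)-6-[(1E,4S)-4-(tert-butyldimethylsilyloxy)-2,6,6-trimethylcyclohex-2-en-1-ylidene]-4-methylhexa-2,4-dienal, via dioxolane acetal 14 (not isolated)
Conditions: 13, t-BuOK, THF, 0 °C → rt; then aq. oxalic acid, THF, rt
Reagents that add atoms: water, O
Why: Wittig reaction of a semi-stabilised ylide with a non-enolisable enal followed by acetal hydrolysis, the standard two-carbon homologation of polyenals; the C10=C11 bond may form as a cis/trans mixture, which should converge on trans at the enal stage under the acidic hydrolysis and at the latest in step 14.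

Step 9
Reactants: 15 retro-C16 aldehyde; 16 2-(triphenylphosphoranylidene)propanal
Product: 17 hydroxy-ring retro-C19 aldehyde silyl ether (2E,4E,6E)-8-[(1E,4S)-4-(tert-butyldimethylsilyloxy)-2,6,6-trimethylcyclohex-2-en-1-ylidene]-2,6-dimethylocta-2,4,6-trienal
Conditions: toluene, 80 °C, dark
Reagents that add atoms: none
Why: Wittig reaction with a formyl-stabilised ylide, which should give the E trisubstituted C12=C13 bond; the α-methyl-branched product is less electrophilic than the unbranched C16 aldehyde, which prevents a second homologation.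

Step 10
Reactants: 17 hydroxy-ring retro-C19 aldehyde silyl ether (the portion destined for the other half)
Product: 18 (2E,4E,6E)-8-[(1E,4S)-4-hydroxy-2,6,6-trimethylcyclohex-2-en-1-ylidene]-2,6-dimethylocta-2,4,6-trienal
Conditions: Bu4NF, AcOH, THF, 0 °C → rt
Reagents that add atoms: none
Why: Fluoride-induced cleavage of the Si–O bond, buffered with AcOH so that the polyenal sees no strong base; the stereocentre is not touched.

Step 11
Reactants: 18 hydroxy retro-C19 aldehyde
Product: 19 dehydro-ring retro-C19 aldehyde (2E,4E,6E)-2,6-dimethyl-8-[(1Z)-2,6,6-trimethylcyclohexa-2,4-dien-1-ylidene]octa-2,4,6-trienal (C8 syn to the gem-dimethyl carbon)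
Conditions: Burgess reagent [methyl N-(triethylammoniosulfonyl)carbamate], benzene, 20 → 50 °C
Reagents that add atoms: none
Why: Burgess dehydration (syn elimination through the sulfamate ester): C4 is sp2, so only the C2 hydrogens can be lost and the new C2=C3 bond forms in conjugation with C4=C5, turning the hydroxy ring into the cyclohexa-2,4-diene ring; the stereocentre is deliberately destroyed here.

Step 12
Reactants: 19 dehydro-ring retro-C19 aldehyde; 8 ethynylmagnesium bromide; 17 hydroxy-ring retro-C19 aldehyde silyl ether
Product: 21 C40 15,15'-yne-14,14'-diol 3'-silyl ether (mixture of C14/C14' epimers), via bromomagnesium alkoxide 20 (not isolated)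
Conditions: 8 (2 equiv), THF, −20 °C, slow addition of 19; t-BuOH (1 equiv), Ar sparge, 20 °C; EtMgBr (1.1 equiv), 35 °C; 17 (0.95 equiv), 0 °C → rt; H2O
Reagents that add atoms: none
Why: The sp carbanion of 8 adds 1,2 to the C14 carbonyl of 19 to give alkoxide 20; after the surplus acetylide has been discharged as acetylene, EtMgBr removes the remaining alkyne hydrogen and the resulting O,C-dimagnesium species adds 1,2 to the C14' carbonyl of 17, so that C14–C15 and C15'–C14' are both made from one acetylene unit. The closest known reaction type is the stepwise addition of acetylene Grignard reagents to two aldehydes to give unsymmetrical 2-yne-1,4-diols, long used to join polyenals. No ring is closed. The two carbinol centres at C14 and C14' arise without any controlling element and are tolerated as a mixture because both are erased in step 13. The step needs 1,2-selectivity and hetero-selectivity: the former is secured by the sp2 α-carbons C13 and C13', which rule out α-enolisation and leave a hard acetylide facing a formyl group, the latter by the order of addition, since 19 meets only mono-acetylide in excess and 17 meets only the pre-formed alkynyl alkoxide. The silyl ether, the C3' centre and both rings are spectators under these basic conditions.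

Step 13
Reactants: 21 C40 ynediol silyl ether
Product: 22 3'-O-(tert-butyldimethylsilyl) ether of the target as a mixture of double-bond isomers (C14=C15 and C15'=C14' not yet uniform)
Conditions: LiAlH4, THF, 0 → 40 °C; H2O/aq. NaOH work-up
Reagents that add atoms: none
Why: Whiting reductive 1,4-elimination as in step 7: hydroalumination of the C15≡C15' bond and loss of both aluminate oxygens give the C14=C15–C15'=C14' diene and complete the conjugated retro-polyene, erasing the C14 and C14' centres; the silyl ether and the C3' centre are inert to LiAlH4.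

Step 14
Reactants: 22 silyl ether isomer mixture
Product: 23 all-trans 3'-O-(tert-butyldimethylsilyl) ether of the target
Conditions: I2 (cat.), hexane–CH2Cl2, daylight, rt, N2; crystallisation
Reagents that add atoms: none
Why: Iodine-catalysed photo-equilibration (reversible addition of iodine atoms) should converge the isomer mixture on the thermodynamically preferred all-trans chain with C8 and C8' syn to the gem-dimethyl carbons; it is run on the silyl ether so that traces of HI cannot dehydrate a free allylic alcohol.

Step 15
Reactants: 23 all-trans silyl ether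
Product: 24 target, (3'S)-anhydroeschscholtzxanthin
Conditions: Bu4NF, AcOH, THF, 0 °C → rt
Reagents that add atoms: none
Why: Fluoride desilylation under buffered, non-acidic conditions, chosen because the allylic C3' alcohol conjugated to the polyene would lose water under acid; the (3'S) centre set in step 2 is released unchanged.

**Compound list**

1 | ketoisophorone, 2,6,6-trimethylcyclohex-2-ene-1,4-dione | CC1=CC(=O)CC(C)(C)C1=O | starting material
2 | (6R)-levodione, (6R)-2,2,6-trimethylcyclohexane-1,4-dione | O=C1[C@H](C)CC(=O)CC1(C)C | intermediate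
3 | (4R,6R)-actinol, (4R,6R)-4-hydroxy-2,2,6-trimethylcyclohexan-1-one | O=C1[C@H](C)C[C@@H](O)CC1(C)C | intermediate
4 | (4R,6R)-4-(tert-butyldimethylsilyloxy)-2,2,6-trimethylcyclohexan-1-one | O=C1[C@H](C)C[C@@H](O[Si](C)(C)C(C)(C)C)CC1(C)C | intermediate
5 | trimethylsilyl enol ether of 4, (4R)-4-(tert-butyldimethylsilyloxy)-2,6,6-trimethyl-1-(trimethylsilyloxy)cyclohex-1-ene | CC1=C(O[Si](C)(C)C)C(C)(C)C[C@H](O[Si](C)(C)C(C)(C)C)C1 | intermediate
6 | (S)-4-(tert-butyldimethylsilyloxy)-2,6,6-trimethylcyclohex-2-en-1-one | O=C1C(C)=C[C@@H](O[Si](C)(C)C(C)(C)C)CC1(C)C | intermediate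
7 | pyruvaldehyde dimethyl acetal, 1,1-dimethoxypropan-2-one | CC(=O)C(OC)OC | starting material
8 | ethynylmagnesium bromide | C#C[Mg]Br | starting material
9 | rac-1,1-dimethoxy-2-methylbut-3-yn-2-ol | C#CC(C)(O)C(OC)OC | intermediate
10 | (4S)-4-(tert-butyldimethylsilyloxy)-1-(3-hydroxy-4,4-dimethoxy-3-methylbut-1-yn-1-yl)-2,6,6-trimethylcyclohex-2-en-1-ol, mixture at both carbinol carbons | COC(OC)C(C)(O)C#CC1(O)C(C)=C[C@@H](O[Si](C)(C)C(C)(C)C)CC1(C)C | intermediate
11 | retro-C14 dimethyl acetal, dimethyl acetal of 12 | COC(OC)/C(C)=C/C=C1/C(C)=C[C@@H](O[Si](C)(C)C(C)(C)C)CC1(C)C | intermediate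
12 | retro-C14 aldehyde, (2E)-4-[(1E,4S)-4-(tert-butyldimethylsilyloxy)-2,6,6-trimethylcyclohex-2-en-1-ylidene]-2-methylbut-2-enal | O=C/C(C)=C/C=C1/C(C)=C[C@@H](O[Si](C)(C)C(C)(C)C)CC1(C)C | intermediate
13 | (1,3-dioxolan-2-ylmethyl)triphenylphosphonium bromide | [Br-].C1COC(C[P+](c2ccccc2)(c2ccccc2)c2ccccc2)O1 | starting material
14 | dioxolane acetal of 15, C10=C11 as cis/trans mixture | C1COC(O1)C=C/C(C)=C/C=C2/C(C)=C[C@@H](O[Si](C)(C)C(C)(C)C)CC2(C)C | intermediate
15 | retro-C16 aldehyde, (2E,4E)-6-[(1E,4S)-4-(tert-butyldimethylsilyloxy)-2,6,6-trimethylcyclohex-2-en-1-ylidene]-4-methylhexa-2,4-dienal | O=C/C=C/C(C)=C/C=C1/C(C)=C[C@@H](O[Si](C)(C)C(C)(C)C)CC1(C)C | intermediate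
16 | 2-(triphenylphosphoranylidene)propanal | CC(C=O)=P(c1ccccc1)(c1ccccc1)c1ccccc1 | starting material
17 | hydroxy-ring retro-C19 aldehyde silyl ether, (2E,4E,6E)-8-[(1E,4S)-4-(tert-butyldimethylsilyloxy)-2,6,6-trimethylcyclohex-2-en-1-ylidene]-2,6-dimethylocta-2,4,6-trienal | O=C/C(C)=C/C=C/C(C)=C/C=C1/C(C)=C[C@@H](O[Si](C)(C)C(C)(C)C)CC1(C)C | intermediate
18 | (2E,4E,6E)-8-[(1E,4S)-4-hydroxy-2,6,6-trimethylcyclohex-2-en-1-ylidene]-2,6-dimethylocta-2,4,6-trienal | O=C/C(C)=C/C=C/C(C)=C/C=C1/C(C)=C[C@@H](O)CC1(C)C | intermediate
19 | dehydro-ring retro-C19 aldehyde, (2E,4E,6E)-2,6-dimethyl-8-[(1Z)-2,6,6-trimethylcyclohexa-2,4-dien-1-ylidene]octa-2,4,6-trienal | CC1=CC=CC(C)(C)\C1=C/C=C(C)/C=C/C=C(C)/C=O | intermediate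
20 | bromomagnesium alkoxide of the C21 ethynyl carbinol from 19 (C14 epimers) | CC1=CC=CC(C)(C)\C1=C/C=C(C)/C=C/C=C(C)/C(O[Mg]Br)C#C | intermediate
21 | C40 15,15'-yne-14,14'-diol, 3'-O-tert-butyldimethylsilyl, (3'S), mixture at C14 and C14' | CC1=CC=CC(C)(C)\C1=C/C=C(C)/C=C/C=C(C)/C(O)C#CC(O)/C(C)=C/C=C/C(C)=C/C=C1/C(C)=C[C@@H](O[Si](C)(C)C(C)(C)C)CC1(C)C | intermediate
22 | 3'-O-tert-butyldimethylsilyl ether of the target, isomer mixture at C14=C15 and C15'=C14' | CC1=CC=CC(C)(C)\C1=C/C=C(C)/C=C/C=C(C)/C=CC=C/C(C)=C/C=C/C(C)=C/C=C1/C(C)=C[C@@H](O[Si](C)(C)C(C)(C)C)CC1(C)C | intermediate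
23 | all-trans 3'-O-tert-butyldimethylsilyl ether of the target | CC1=CC=CC(C)(C)\C1=C/C=C(C)/C=C/C=C(C)/C=C/C=C/C(C)=C/C=C/C(C)=C/C=C1/C(C)=C[C@@H](O[Si](C)(C)C(C)(C)C)CC1(C)C | intermediate
24 | (3'S)-anhydroeschscholtzxanthin, all-trans retro-carotenoid with a 2,6,6-trimethylcyclohexa-2,4-dienylidene end and a (4S)-4-hydroxy-2,6,6-trimethylcyclohex-2-enylidene end | CC1=CC=CC(C)(C)\C1=C/C=C(C)/C=C/C=C(C)/C=C/C=C/C(C)=C/C=C/C(C)=C/C=C1/C(C)=C[C@@H](O)CC1(C)C | target

**Step count**

Total steps: 15. Longest linear sequence: 14 steps (steps 1–4 and 6–15; step 5 is a one-step side branch).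

**Steps most likely to fail**

Step 12. Incomplete discharge of the surplus acetylide or slow C-metalation of the alkoxide would divert the silyl aldehyde into homo-adducts, and the aggregated magnesium alkoxide–acetylide may add sluggishly to the α-methyl enal. The fallback uses a differentiated acetylene in separate operations. It sets out from 19: Me3SiC≡CLi (THF, −78 °C) gives the C21 trimethylsilylalkynyl carbinol F1. K2CO3 in MeOH removes the silyl group to give the C21 ethynyl carbinol F2. F2 is converted into its O,C-dianion with n-BuLi (2 equiv, THF, −78 °C) and 17 is added. The route is rejoined at 21.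

Step 7. The reductive elimination may stall at the ene-diol or allenyl carbinol stage at the two hindered tertiary alkoxides, or the allylic silyl ether may ionise during acetal cleavage. The fallback replaces the reductive elimination by a carbonyl transposition and sets out from 6. Ethynylmagnesium bromide 8 (CeCl3, THF) gives the ring ethynyl carbinol F3. Meyer–Schuster rearrangement (VO(OSiPh3)3 cat., xylene, 120 °C) gives the ring-ylidene acetaldehyde F4. Horner–Wadsworth–Emmons reaction with triethyl 2-phosphonopropionate (NaH, THF) gives the retro-C14 ethyl ester F5. i-Bu2AlH (CH2Cl2, −78 °C) gives the retro-C14 allylic alcohol F6. MnO2 oxidation rejoins the route at 12.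

Step 13. Hydride may be delivered at a remote position of the long polyene, or the sequence may stop after one oxygen is lost, giving dihydro or allenic by-products. The fallback separates reduction and deoxygenation and sets out from 21. NaAlH2(OCH2CH2OMe)2 (THF, 0 °C) reduces only the triple bond and gives the (E)-15,15'-ene-14,14'-diol F7. Low-valent titanium (TiCl3/LiAlH4, THF, rt) then removes both hydroxyl groups in a reductive 1,4-elimination. The route is rejoined at 22.

Further compounds
F1 | step 12 | C21 trimethylsilylalkynyl carbinol from 19 (C14 epimers) | CC1=CC=CC(C)(C)\C1=C/C=C(C)/C=C/C=C(C)/C(O)C#C[Si](C)(C)C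
F2 | step 12 | C21 ethynyl carbinol from 19 (C14 epimers) | CC1=CC=CC(C)(C)\C1=C/C=C(C)/C=C/C=C(C)/C(O)C#C
F3 | step 7 | (4S)-4-(tert-butyldimethylsilyloxy)-1-ethynyl-2,6,6-trimethylcyclohex-2-en-1-ol (C1 epimers) | C#CC1(O)C(C)=C[C@@H](O[Si](C)(C)C(C)(C)C)CC1(C)C
F4 | step 7 | 2-[(1E,4S)-4-(tert-butyldimethylsilyloxy)-2,6,6-trimethylcyclohex-2-en-1-ylidene]acetaldehyde | O=C/C=C1/C(C)=C[C@@H](O[Si](C)(C)C(C)(C)C)CC1(C)C
F5 | step 7 | ethyl (2E)-4-[(1E,4S)-4-(tert-butyldimethylsilyloxy)-2,6,6-trimethylcyclohex-2-en-1-ylidene]-2-methylbut-2-enoate | CCOC(=O)/C(C)=C/C=C1/C(C)=C[C@@H](O[Si](C)(C)C(C)(C)C)CC1(C)C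
F6 | step 7 | (2E)-4-[(1E,4S)-4-(tert-butyldimethylsilyloxy)-2,6,6-trimethylcyclohex-2-en-1-ylidene]-2-methylbut-2-en-1-ol | OC/C(C)=C/C=C1/C(C)=C[C@@H](O[Si](C)(C)C(C)(C)C)CC1(C)C
F7 | step 13 | C40 (15E)-15,15'-ene-14,14'-diol, 3'-O-tert-butyldimethylsilyl (C14/C14' epimers) | CC1=CC=CC(C)(C)\C1=C/C=C(C)/C=C/C=C(C)/C(O)/C=C/C(O)/C(C)=C/C=C/C(C)=C/C=C1/C(C)=C[C@@H](O[Si](C)(C)C(C)(C)C)CC1(C)C
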